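**Retrosynthetic overview**

1. Ring A is the ring that carries the side chain and ring B the ring with the C5/C8 oxygens. The target comes from a 1-acetoxy-4-silyloxy-naphthalene-5,8-dione by fluoride/methanolysis, this from (NH4)2Ce(NO3)6 oxidation of the 5,8-dimethoxy ring B, and the ester from Steglich acylation with (R)-2-methylbutanoic acid.
2. The C1′ stereocentre and the (E)-alkene come from an amino-alcohol-catalysed alkenylzinc addition (alkenyl from 2-methylbut-3-yn-2-ol) to a naphthaldehyde, made by Lemieux–Johnson cleavage of a vinylnaphthalene.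
3. Ring A comes from thermal ring expansion of a 4-aryl-4-silyloxy-3-vinylcyclobutenone: a temporary four-membered ring opens to a dienylketene whose ketene carbon closes onto the arene, forming the C4–C4a bond of the naphthoquinone.
4. Enabling feature: ring A is C1(=O)–C2(R)=C3(H)–C4(=O), the four carbons of a cyclobutenone oxygenated at both ends, and ring B has oxygen at C5 and C8, so the 2,5-dimethoxyphenyl partner has only one free ortho carbon, the future C4a.
5. The cyclobutenone comes from isopropyl semisquarate (from diisopropyl squarate), 2,5-dimethoxyphenyllithium and a vinyl Grignard/Stork–Danheiser step. Ring order: ring B and the four-membered ring are bought, ring A is made last, in the key step.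

Key step: step 4

Assumption: the two naphthazarin tautomers (1,4-dione/5,8-diol and 5,8-dione/1,4-diol) interconvert by fast proton transfer, so the 1,4-dihydroxy-5,8-dione formed in step 10 is the compound drawn in the target SMILES; (R)-2-methylbutanoic acid is taken as a purchasable single enantiomer.

**Route**

Step 1
Reactants: 1 diisopropyl squarate (3,4-diisopropoxycyclobut-3-ene-1,2-dione)
Product: 3 3-isopropoxycyclobut-3-ene-1,2-dione (isopropyl semisquarate), via hydroxycyclobutenone 2 (not isolated)
Conditions: LiAlH(OtBu)3, THF, −78 to −20 °C; aq HCl quench; then conc. HCl (cat.), CH2Cl2, rt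
Reagents that add atoms: water, O
Why: The bulky hydride should reduce one vinylogous ester carbonyl only, and acid ionisation of the resulting carbinol with hydrolysis of the oxocarbenium ion (loss of isopropanol) should give the semisquarate; this is the standard squarate reduction–hydrolysis sequence.

Step 2
Reactants: 4 2-bromo-1,4-dimethoxybenzene; 3 isopropyl semisquarate
Product: 7 4-[(tert-butyldimethylsilyl)oxy]-4-(2,5-dimethoxyphenyl)-3-isopropoxycyclobut-2-en-1-one (racemic), via aryllithium 5 (not isolated), via lithium alkoxide 6 (not isolated)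
Conditions: n-BuLi, THF, −78 °C; cannulate into 3, THF, −78 °C; TBSOTf, −78 to −20 °C
Reagents that add atoms: tert-butyldimethylsilyl trifluoromethanesulfonate (TBSOTf), CC(C)(C)[Si](C)(C)OS(=O)(=O)C(F)(F)F
Why: Bromine–lithium exchange gives the aryllithium, which should add 1,2 to the more electrophilic carbonyl of 3 (the one on the isopropoxy-bearing carbon; the other is deactivated as a vinylogous ester), and the tertiary alkoxide is silylated in the flask before it can ring-open; organolithium addition to a squarate ester.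

Step 3
Reactants: 7 4-[(tert-butyldimethylsilyl)oxy]-4-(2,5-dimethoxyphenyl)-3-isopropoxycyclobut-2-en-1-one
Product: 10 4-[(tert-butyldimethylsilyl)oxy]-4-(2,5-dimethoxyphenyl)-3-vinylcyclobut-2-en-1-one (racemic), via magnesium alkoxide 8 (not isolated), via tertiary alcohol 9 (not isolated)
Conditions: CH2=CHMgBr, THF, −78 to 0 °C; then 1 M HCl, THF, 0 °C
Reagents that add atoms: vinylmagnesium bromide, C=C[Mg]Br; water, O
Why: 1,2-Addition to the vinylogous ester carbonyl and acid hydrolysis of the enol ether with loss of isopropanol (Stork–Danheiser transposition) should give the 3-vinyl enone; because both the old and the new carbonyl carbon are bonded to the silyloxy carbon, a direct addition–elimination would give the same constitution, with CH opposite the silyloxy carbon.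

Step 4
Reactants: 10 4-[(tert-butyldimethylsilyl)oxy]-4-(2,5-dimethoxyphenyl)-3-vinylcyclobut-2-en-1-one
Product: 14 4-[(tert-butyldimethylsilyl)oxy]-5,8-dimethoxy-3-vinylnaphthalen-1-yl acetate, via dienylketene 11 (not isolated), via bicyclic dienone 12 (not isolated), via naphthol 13 (not isolated)
Conditions: p-xylene (0.02 M, degassed), 138 °C, 1–2 h; then rt, Ac2O, Et3N, DMAP (cat.)
Reagents that add atoms: acetic anhydride, CC(=O)OC(C)=O
Why: Heating opens the cyclobutenone by conrotatory 4π electrocyclic cleavage of the bond between the carbonyl carbon and the silyloxy-bearing carbon, and because the silyloxy donor rotates outward the aryl group ends up cis to the ketene in dienylketene 11. A thermal 6π electrocyclisation (disrotatory, six-membered closure over the ketene C=C, the central C=C and the aryl ipso–ortho bond) then joins the ketene carbon, which becomes the quinone carbonyl carbon next to the ring CH, to the free ortho carbon of the arene, which becomes the ring-fusion carbon, and so closes ring A; dienone 12 aromatises by tautomerism to naphthol 13. This is the Moore–Liebeskind ring expansion of 4-aryl-4-oxygenated cyclobutenones, which has close precedent for 1,4-dioxygenated naphthalenes. No stereocentre is created and the racemic carbon of 10 is destroyed. The site selectivity is secured by the substrate: the other ortho carbon carries a methoxy group, and the vinyl group sits trans to the arene on the central double bond, so it cannot enter a competing electrocyclisation. Acetylation in the same flask protects the air-sensitive naphthol and makes ring A electron-poor for step 9.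

Step 5
Reactants: 14 4-[(tert-butyldimethylsilyl)oxy]-5,8-dimethoxy-3-vinylnaphthalen-1-yl acetate
Product: 15 4-[(tert-butyldimethylsilyl)oxy]-3-formyl-5,8-dimethoxynaphthalen-1-yl acetate
Conditions: OsO4 (2 mol%), NaIO4, 2,6-lutidine, dioxane/H2O 3:1, rt
Reagents that add atoms: osmium tetroxide (oxygen carrier, regenerated), O=[Os](=O)(=O)=O; sodium periodate (terminal oxygen source), [Na+].[O-]I(=O)(=O)=O
Why: Lemieux–Johnson oxidation: the terminal styrene-type alkene is dihydroxylated far faster than the arene and the diol is cleaved by periodate, while the aryl acetate and silyl ether are inert.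

Step 6
Reactants: 16 2-methylbut-3-yn-2-ol
Product: 17 triethyl[(2-methylbut-3-yn-2-yl)oxy]silane
Conditions: TESCl, imidazole, DMF, 0 °C to rt
Reagents that add atoms: chlorotriethylsilane (TESCl), CC[Si](Cl)(CC)CC
Why: Standard silyl ether formation, so that the tertiary hydroxyl group does not consume the borane or the zinc reagent in step 7.

Step 7
Reactants: 17 triethyl[(2-methylbut-3-yn-2-yl)oxy]silane; 15 4-[(tert-butyldimethylsilyl)oxy]-3-formyl-5,8-dimethoxynaphthalen-1-yl acetate
Product: 21 4-[(tert-butyldimethylsilyl)oxy]-3-[(1R,2E)-1-hydroxy-4-methyl-4-(triethylsilyloxy)pent-2-en-1-yl]-5,8-dimethoxynaphthalen-1-yl acetate, via alkenylborane 18 (not isolated), via alkenylzinc 19 (not isolated), via zinc alkoxide 20 (not isolated)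
Conditions: BH3·SMe2, cyclohexene, toluene, 0 °C (gives Cy2BH); 17, 0 °C to rt; Me2Zn, −78 °C; (+)-MIB (5 mol%), then 15, −20 to 0 °C; aq NH4Cl
Reagents that add atoms: none
Why: Syn-hydroboration of the terminal alkyne, boron-to-zinc transmetalation and amino-alcohol-catalysed alkenylzinc addition to the aldehyde should give the (E)-allylic alcohol; (+)-MIB, (2R)-3-exo-morpholinoisoborneol, should deliver the alkenyl group to the Re face of the aldehyde (its enantiomer gives Si-face addition to aryl aldehydes), which sets C1′ as R.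

Step 8
Reactants: 21 the (1R,2E)-allylic alcohol; 22 (2R)-2-methylbutanoic acid
Product: 23 (1R,2E)-1-{4-acetoxy-1-[(tert-butyldimethylsilyl)oxy]-5,8-dimethoxynaphthalen-2-yl}-4-methyl-4-(triethylsilyloxy)pent-2-en-1-yl (2R)-2-methylbutanoate
Conditions: DCC, DMAP (0.2 equiv), CH2Cl2, 0 °C to rt
Reagents that add atoms: none
Why: Steglich esterification acylates the secondary alcohol at oxygen, so C1′ is untouched, and the α-stereocentre of the saturated acid should not epimerise under carbodiimide/DMAP activation.

Step 9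
Reactants: 23 the naphthalene ester
Product: 24 (1R,2E)-1-{4-acetoxy-1-[(tert-butyldimethylsilyl)oxy]-5,8-dioxo-5,8-dihydronaphthalen-2-yl}-4-methyl-4-(triethylsilyloxy)pent-2-en-1-yl (2R)-2-methylbutanoate
Conditions: (NH4)2Ce(NO3)6 (2.5 equiv), MeCN/H2O 4:1, 0 °C, 15 min
Reagents that add atoms: water, O
Why: Oxidative demethylation by tetravalent cerium should take place in the electron-rich 5,8-dimethoxy ring B, because ring A is deactivated by the acetoxy group and carries the acyloxyalkyl chain, which is known to steer this oxidation to the other ring of tetraoxygenated naphthalenes.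

Step 10
Reactants: 24 the ring-B quinone
Product: 26 (1R,2E)-1-(5,8-dihydroxy-1,4-dioxo-1,4-dihydronaphthalen-2-yl)-4-hydroxy-4-methylpent-2-en-1-yl (2R)-2-methylbutanoate, via hydroxy acetate 25 (not isolated)
Conditions: Bu4NF/AcOH (1:1), THF, 0 °C to rt; then MeOH, K2CO3 (cat.), 0 °C, 10 min; AcOH
Reagents that add atoms: none
Why: Buffered fluoride desilylation should cleave the aryl silyl ether (a vinylogous silyl ester of the quinone) and the tertiary silyl ether, and the remaining peri-acetoxy group is an activated aryl ester (its leaving group is the chelated naphthazarin monoanion) that brief methanolysis should remove much faster than the hindered secondary 2-methylbutanoate; proton tautomerism then gives the naphthazarin as drawn.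

**Compound list**

1 | diisopropyl squarate (3,4-diisopropoxycyclobut-3-ene-1,2-dione) | CC(C)OC1=C(OC(C)C)C(=O)C1=O | starting material
2 | 4-hydroxy-2,3-diisopropoxycyclobut-2-en-1-one (racemic) | CC(C)OC1=C(OC(C)C)C(=O)C1O | intermediate
3 | 3-isopropoxycyclobut-3-ene-1,2-dione (isopropyl semisquarate) | CC(C)OC1=CC(=O)C1=O | intermediate
4 | 2-bromo-1,4-dimethoxybenzene | COc1ccc(OC)c(Br)c1 | starting material
5 | (2,5-dimethoxyphenyl)lithium | [Li]c1cc(OC)ccc1OC | intermediate
6 | lithium 1-(2,5-dimethoxyphenyl)-2-isopropoxy-4-oxocyclobut-2-en-1-olate (racemic) | [Li]OC1(c2cc(OC)ccc2OC)C(OC(C)C)=CC1=O | intermediate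
7 | 4-[(tert-butyldimethylsilyl)oxy]-4-(2,5-dimethoxyphenyl)-3-isopropoxycyclobut-2-en-1-one (racemic) | CC(C)OC1=CC(=O)C1(O[Si](C)(C)C(C)(C)C)c1cc(OC)ccc1OC | intermediate
8 | bromomagnesium alkoxide of 9 (racemic diastereomer mixture) | CC(C)OC1=CC(O[Mg]Br)(C=C)C1(O[Si](C)(C)C(C)(C)C)c1cc(OC)ccc1OC | intermediate
9 | 4-[(tert-butyldimethylsilyl)oxy]-4-(2,5-dimethoxyphenyl)-3-isopropoxy-1-vinylcyclobut-2-en-1-ol (racemic diastereomer mixture) | CC(C)OC1=CC(O)(C=C)C1(O[Si](C)(C)C(C)(C)C)c1cc(OC)ccc1OC | intermediate
10 | 4-[(tert-butyldimethylsilyl)oxy]-4-(2,5-dimethoxyphenyl)-3-vinylcyclobut-2-en-1-one (racemic) | C=CC1=CC(=O)C1(O[Si](C)(C)C(C)(C)C)c1cc(OC)ccc1OC | intermediate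
11 | (3E)-4-[(tert-butyldimethylsilyl)oxy]-4-(2,5-dimethoxyphenyl)-3-vinylbuta-1,3-dien-1-one (dienylketene) | O=C=C/C(C=C)=C(/O[Si](C)(C)C(C)(C)C)c1cc(OC)ccc1OC | intermediate
12 | 4-[(tert-butyldimethylsilyl)oxy]-5,8-dimethoxy-3-vinyl-8aH-naphthalen-1-one (racemic) | C=CC1=CC(=O)C2C(OC)=CC=C(OC)C2=C1O[Si](C)(C)C(C)(C)C | intermediate
13 | 4-[(tert-butyldimethylsilyl)oxy]-5,8-dimethoxy-3-vinylnaphthalen-1-ol | C=Cc1cc(O)c2c(OC)ccc(OC)c2c1O[Si](C)(C)C(C)(C)C | intermediate
14 | 4-[(tert-butyldimethylsilyl)oxy]-5,8-dimethoxy-3-vinylnaphthalen-1-yl acetate | C=Cc1cc(OC(C)=O)c2c(OC)ccc(OC)c2c1O[Si](C)(C)C(C)(C)C | intermediate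
15 | 4-[(tert-butyldimethylsilyl)oxy]-3-formyl-5,8-dimethoxynaphthalen-1-yl acetate | O=Cc1cc(OC(C)=O)c2c(OC)ccc(OC)c2c1O[Si](C)(C)C(C)(C)C | intermediate
16 | 2-methylbut-3-yn-2-ol | CC(C)(O)C#C | starting material
17 | triethyl[(2-methylbut-3-yn-2-yl)oxy]silane | CC[Si](CC)(CC)OC(C)(C)C#C | intermediate
18 | dicyclohexyl[(1E)-3-methyl-3-(triethylsilyloxy)but-1-en-1-yl]borane | CC[Si](CC)(CC)OC(C)(C)/C=C/B(C1CCCCC1)C1CCCCC1 | intermediate
19 | methyl[(1E)-3-methyl-3-(triethylsilyloxy)but-1-en-1-yl]zinc | CC[Si](CC)(CC)OC(C)(C)/C=C/[Zn]C | intermediate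
20 | methylzinc alkoxide of 21 | C[Zn]O[C@H](/C=C/C(C)(C)O[Si](CC)(CC)CC)c1cc(OC(C)=O)c2c(OC)ccc(OC)c2c1O[Si](C)(C)C(C)(C)C | intermediate
21 | 4-[(tert-butyldimethylsilyl)oxy]-3-[(1R,2E)-1-hydroxy-4-methyl-4-(triethylsilyloxy)pent-2-en-1-yl]-5,8-dimethoxynaphthalen-1-yl acetate | O[C@H](/C=C/C(C)(C)O[Si](CC)(CC)CC)c1cc(OC(C)=O)c2c(OC)ccc(OC)c2c1O[Si](C)(C)C(C)(C)C | intermediate
22 | (2R)-2-methylbutanoic acid | CC[C@@H](C)C(=O)O | starting material
23 | (1R,2E)-1-{4-acetoxy-1-[(tert-butyldimethylsilyl)oxy]-5,8-dimethoxynaphthalen-2-yl}-4-methyl-4-(triethylsilyloxy)pent-2-en-1-yl (2R)-2-methylbutanoate | CC[C@@H](C)C(=O)O[C@H](/C=C/C(C)(C)O[Si](CC)(CC)CC)c1cc(OC(C)=O)c2c(OC)ccc(OC)c2c1O[Si](C)(C)C(C)(C)C | intermediate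
24 | (1R,2E)-1-{4-acetoxy-1-[(tert-butyldimethylsilyl)oxy]-5,8-dioxo-5,8-dihydronaphthalen-2-yl}-4-methyl-4-(triethylsilyloxy)pent-2-en-1-yl (2R)-2-methylbutanoate | CC[C@@H](C)C(=O)O[C@H](/C=C/C(C)(C)O[Si](CC)(CC)CC)c1cc(OC(C)=O)c2C(=O)C=CC(=O)c2c1O[Si](C)(C)C(C)(C)C | intermediate
25 | (1R,2E)-1-(4-acetoxy-1-hydroxy-5,8-dioxo-5,8-dihydronaphthalen-2-yl)-4-hydroxy-4-methylpent-2-en-1-yl (2R)-2-methylbutanoate | CC[C@@H](C)C(=O)O[C@H](/C=C/C(C)(C)O)c1cc(OC(C)=O)c2C(=O)C=CC(=O)c2c1O | intermediate
26 | (1R,2E)-1-(5,8-dihydroxy-1,4-dioxo-1,4-dihydronaphthalen-2-yl)-4-hydroxy-4-methylpent-2-en-1-yl (2R)-2-methylbutanoate | CC[C@@H](C)C(=O)O[C@H](/C=C/C(C)(C)O)C1=CC(=O)c2c(O)ccc(O)c2C1=O | target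

**Step count and risks**

Total steps: 10. Longest linear sequence: 9 steps (steps 1–5 and 7–10; step 6 is a side branch).

Steps most likely to fail:

Step 7. Alkenyl transfer to the aldehyde, which is flanked by a bulky ortho silyloxy group, may be slow and poorly face-selective, and methyl transfer from Me2Zn may compete. The fallback sets out from 15 and comes back at 21. The alkenylzinc 19 would be added to 15 without the chiral ligand to give the racemic allylic alcohol F1. A Sharpless kinetic resolution (Ti(OiPr)4, D-(−)-diisopropyl tartrate, t-BuOOH (0.6 equiv), 4 Å sieves, CH2Cl2, −20 °C) should then epoxidise the (S)-enantiomer to the erythro epoxy alcohol F2 and leave the (R)-alcohol 21. The tartrate is chosen by the usual mnemonic; here the aryl group takes the place of the alkyl group of the standard cases, which inverts the CIP label of the slow-reacting enantiomer.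

Step 9. The oxidation may stray into ring A through oxidative loss of the silyl ether, or the acidic oxidant may ionise the benzylic, allylic ester. The fallback sets out from 23 and comes back at 24. Anodic oxidation in methanol (Pt anode, LiClO4, 2,6-lutidine, MeOH, 0 °C, constant current) should give the ring-B bis(dimethyl ketal) F3, since methoxylation can only occur at the two methoxy-bearing carbons. Mild hydrolysis (oxalic acid on wet silica, CH2Cl2) would then release quinone 24.

Step 10. The side-chain ester may undergo methanolysis, or the naphthazarin anion may degrade, during removal of the aryl acetate. The fallback sets out from 21 and comes back at 26; it moves the acylation to the end so that no side-chain ester is present during deprotection. Alcohol 21 would be oxidised with (NH4)2Ce(NO3)6 (MeCN/H2O, 0 °C) to the quinone alcohol F4. Deprotection (Bu4NF/AcOH, THF; then K2CO3, MeOH, 0 °C) would give the parent naphthazarin diol F5. A final Steglich acylation with 22 (DCC, DMAP, CH2Cl2) should give 26 at the secondary alcohol only, because the chelated phenols and the tertiary alcohol are unreactive.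

Further compounds
F1 | step 7 | 4-[(tert-butyldimethylsilyl)oxy]-3-[(2E)-1-hydroxy-4-methyl-4-(triethylsilyloxy)pent-2-en-1-yl]-5,8-dimethoxynaphthalen-1-yl acetate (racemate) | OC(/C=C/C(C)(C)O[Si](CC)(CC)CC)c1cc(OC(C)=O)c2c(OC)ccc(OC)c2c1O[Si](C)(C)C(C)(C)C
F2 | step 7 | 4-[(tert-butyldimethylsilyl)oxy]-3-{(R)-hydroxy[(2R,3S)-3-[2-(triethylsilyloxy)propan-2-yl]oxiran-2-yl]methyl}-5,8-dimethoxynaphthalen-1-yl acetate | O[C@@H]([C@H]1O[C@@H]1C(C)(C)O[Si](CC)(CC)CC)c1cc(OC(C)=O)c2c(OC)ccc(OC)c2c1O[Si](C)(C)C(C)(C)C
F3 | step 9 | (1R,2E)-1-{4-acetoxy-1-[(tert-butyldimethylsilyl)oxy]-5,5,8,8-tetramethoxy-5,8-dihydronaphthalen-2-yl}-4-methyl-4-(triethylsilyloxy)pent-2-en-1-yl (2R)-2-methylbutanoate | CC[C@@H](C)C(=O)O[C@H](/C=C/C(C)(C)O[Si](CC)(CC)CC)c1cc(OC(C)=O)c2c(c1O[Si](C)(C)C(C)(C)C)C(OC)(OC)C=CC2(OC)OC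
F4 | step 10 | 4-[(tert-butyldimethylsilyl)oxy]-3-[(1R,2E)-1-hydroxy-4-methyl-4-(triethylsilyloxy)pent-2-en-1-yl]-5,8-dioxo-5,8-dihydronaphthalen-1-yl acetate | O[C@H](/C=C/C(C)(C)O[Si](CC)(CC)CC)c1cc(OC(C)=O)c2C(=O)C=CC(=O)c2c1O[Si](C)(C)C(C)(C)C
F5 | step 10 | 2-[(1R,2E)-1,4-dihydroxy-4-methylpent-2-en-1-yl]-5,8-dihydroxynaphthalene-1,4-dione | O[C@H](/C=C/C(C)(C)O)C1=CC(=O)c2c(O)ccc(O)c2C1=O
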